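5.52 is the number to carry: the constant of the over-reaction step times the 4.0 min on offer, the wear number N, which counts how many ring lifetimes of 0.725 min fit into the run in eta or the mean stay in theta.

- eta: substrate 2.0 mM; time 4.0 min; everything together in a closed stirred flask, run for 4.0 min
- theta: substrate 2.0 mM; one stirred flow tank at steady state, fed with the mixture as stated, mean residence time 4.0 min

    substrate → ring (k1 = 0.082 /s)
    substrate + substrate ⇌ open dimer (K2 = 490 /M, k2 = 11 /M/s)
    substrate + ring → side product (k3 = 4.1 /M/s)
    ring → over-reaction product (k4 = 0.023 /s)
    substrate ⇌ dormant form (K5 = 6.1, k5 = 0.035 /s)

- the set-up with the highest share of ring in all that became ring or open dimer or side product or over-reaction product, at the outlet or at the end ("none" if the first two lie within 2 percentage points) (eta / theta / none)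
- share of ring in all that became ring or open dimer or side product or over-reaction product, at the outlet or at the end, eta
- share of ring in all that became ring or open dimer or side product or over-reaction product, at the outlet or at the end, theta

- a species is counted by the substrate in it: one open dimer or side product counts as two
- a step written with two of one species runs at k times the square of its concentration and takes two of it each time
- the stated concentrations are those of everything mixed, before any reaction; amounts are the same in each set-up
- run time (eta): 4.0 min

Turn the constants into times at the charge and the two first-order steps out of substrate give it a forward lifetime of 0.142 min, shorter than the lifetime of ring, so I treat ring as made at once. Its half-life by over-reaction, 0.50 min, is shorter than its half-life against substrate as charged, 1.4 min, so I set the side product aside, and I set the open dimer aside as well, which is a bet and not a finding. In the tank of theta, c(ring) leaves with the outflow while it wears, which gives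

share, theta ≈ 1/(1 + N) = 15.3%

In the closed flask of eta there is no outflow, and the same wear gives

share, eta ≈ e^(−N) = 0.401%

That is the weak link, since by my reckoning from the two forward constants 29.9% of the substrate goes into the dormant form, a resting state that returns it slowly. So I reforge it for eta, taking the back constant of the dormant step times the part of returning substrate that goes on to ring:

drip = 0.241 /min

dormant form at the end ≈ 11.4% of the charge

ring per dormant form = drip/(wear constant − drip) = 0.212

share, eta ≈ [0.212 × dormant form + ring left of the first burst]/(charge − dormant form) = 3.04%

I commit to theta, at 15.3% against 3.04% for eta.

The forecast named theta, with 3.4% for eta and 14.9% for theta, on the ground that “far more ring survives at the outlet”; its eta figure stands above mine.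

The simulation gives theta, with 3.55% in eta and 14.9% in theta.

Both set-ups offer ring the same N of 5.52, yet the share in theta falls from 14.9% to 3.55% when the back-mixing in the tank is taken away, so back-mixing is the main reason for the gap. N holds no concentration, since the over-reaction step takes no partner, so the neighbour of eta charged with 5.0 mM of substrate keeps N at 5.52, and its share reads 3.78%.

(The rate constants were set for the occasion; the run is a simulation.)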